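**Strategy.** The route rests on cutting the methylene bridge at its bond to C3 of the 4-hydroxy-2-pyranone ring. The key step exploits the free phenol OH on the benzene-ring carbon next to the bridge-bearing carbon, and the nucleophilic pyranone C3 flanked by the C2 lactone carbonyl and the C4 enol. A phenolic Mannich base (ArCH2NMe2) loses dimethylamine on heating to give an ortho-quinone methide, which the pyranone captures by conjugate addition. This forms the CH2–C3 bond and completes the unprotected target in one operation. The precursor is the (R)-2-methylbutanoyl, prenyl, O-methyl phloroglucinol carrying the CH2NMe2 group; the partner is 6-ethyl-4-hydroxy-5-methyl-2-pyranone.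

Key step: step 7

Remark: (2R)-2-methylbutanoic acid 5 is assumed to be purchased as the single enantiomer and phloroglucinol 6 in its anhydrous form; 3 is drawn as the triketo tautomer although it is largely enolised.

**Step 1**
Reactants: 1 methyl 3-oxopentanoate; 2 N-methoxy-N-methylpropanamide
Product: 3 methyl 4-methyl-3,5-dioxoheptanoate
Conditions: LDA (2.2 equiv), THF, −78 to 0 °C; then 2, −78 to 0 °C; 1 M HCl
Reagents that add atoms: none
Why: γ-Acylation of a β-keto ester dianion, which should react at its more basic C4 carbon with the Weinreb amide, whose chelated tetrahedral adduct prevents over-addition until work-up.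

**Step 2**
Reactants: 3 methyl 4-methyl-3,5-dioxoheptanoate
Product: 4 6-ethyl-4-hydroxy-5-methyl-2H-pyran-2-one
Conditions: DBU, toluene, reflux; then 1 M HCl
Reagents that add atoms: none
Why: Base-mediated enol lactonisation of a 3,5-dioxo ester (the C5 enol oxygen displaces methoxide from the ester), a standard 4-hydroxy-2-pyranone synthesis that also removes the C4 stereocentre of 3.

**Step 3**
Reactants: 5 (2R)-2-methylbutanoic acid; 6 phloroglucinol
Product: 8 (2R)-2-methyl-1-(2,4,6-trihydroxyphenyl)butan-1-one, via (2R)-2-methylbutanoyl chloride 7 (not isolated)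
Conditions: (COCl)2, cat. DMF, CH2Cl2, 0 °C to rt; then 6, AlCl3 (3 equiv), CH2Cl2/MeNO2, 0 °C to rt; aq. HCl
Reagents that add atoms: oxalyl chloride, ClC(=O)C(=O)Cl (supplies the chlorine of intermediate 7 only)
Why: Friedel–Crafts C-acylation of the symmetric, highly activated triol, in which the first acyl group deactivates the ring against a second acylation and the low temperature should keep the acid chloride and the chelated ketone from enolising, so the (R)-centre bought with 5 is carried through.

**Step 4**
Reactants: 8 (2R)-2-methyl-1-(2,4,6-trihydroxyphenyl)butan-1-one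
Product: 9 (2R)-2-methyl-1-[2,4,6-trihydroxy-3-(3-methylbut-2-en-1-yl)phenyl]butan-1-one
Conditions: prenyl bromide (1.0 equiv), DBU (1.0 equiv), THF, 0 °C to rt
Reagents that add atoms: prenyl bromide (1-bromo-3-methylbut-2-ene), CC(C)=CCBr
Why: C-alkylation of the ambident acylphloroglucinol phenoxide (base-mediated C-prenylation), where the two free ring carbons are equivalent so mono-alkylation should give one regioisomer and limiting the bromide restrains a second prenylation.

**Step 5**
Reactants: 9 (2R)-2-methyl-1-[2,4,6-trihydroxy-3-(3-methylbut-2-en-1-yl)phenyl]butan-1-one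
Product: 10 (2R)-1-[2,6-dihydroxy-4-methoxy-3-(3-methylbut-2-en-1-yl)phenyl]-2-methylbutan-1-one
Conditions: Me2SO4 (1.0 equiv), K2CO3 (1.0 equiv), acetone, 0 °C to rt
Reagents that add atoms: dimethyl sulfate, COS(=O)(=O)OC
Why: Williamson O-methylation of the most acidic phenol, since the 4-OH para to the acyl group is not hydrogen-bonded whereas the 2- and 6-OH are chelated to the ketone, so one equivalent of base and electrophile should methylate the 4-OH selectively.

**Step 6**
Reactants: 10 (2R)-1-[2,6-dihydroxy-4-methoxy-3-(3-methylbut-2-en-1-yl)phenyl]-2-methylbutan-1-one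
Product: 11 (2R)-1-{3-[(dimethylamino)methyl]-2,6-dihydroxy-4-methoxy-5-(3-methylbut-2-en-1-yl)phenyl}-2-methylbutan-1-one
Conditions: Eschenmoser's salt (1.1 equiv), Et3N (1.1 equiv), CH2Cl2, 0 °C to rt
Reagents that add atoms: Eschenmoser's salt (N,N-dimethylmethyleneiminium iodide), C=[N+](C)C.[I-]
Why: Phenol Mannich reaction (aromatic aminomethylation by a preformed iminium salt) at the only unsubstituted ring carbon, which is ortho to OH, ortho to OMe and para to the second OH.

**Step 7**
Reactants: 11 (2R)-1-{3-[(dimethylamino)methyl]-2,6-dihydroxy-4-methoxy-5-(3-methylbut-2-en-1-yl)phenyl}-2-methylbutan-1-one; 4 6-ethyl-4-hydroxy-5-methyl-2H-pyran-2-one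
Product: 13 6-ethyl-4-hydroxy-5-methyl-3-{[2,4-dihydroxy-6-methoxy-3-((2R)-2-methylbutanoyl)-5-(3-methylbut-2-en-1-yl)phenyl]methyl}-2H-pyran-2-one (CNP0279667.1), via ortho-quinone methide 12 (not isolated)
Conditions: 4 (1.5 equiv), 1,4-dioxane, 90 °C, N2 stream
Reagents that add atoms: none
Why: Mannich-base quinone-methide generation followed by Michael addition, the way phenolic Mannich bases alkylate C–H acids such as 4-hydroxycoumarins: the acidic pyranone 4 protonates the benzylic amine of 11, the ammonium phenol loses Me2NH to give quinone methide 12, and the pyranonate adds through C3 to the exocyclic CH2, after which rearomatisation and tautomerisation give 13. No ring is closed and no stereocentre is formed; the (R)-centre alpha to the hydrogen-bonded aryl ketone is remote and sees only near-neutral conditions that should not enolise it. On the electrophile, the CH2NMe2 carbon is the only benzylic leaving-group site, and the quinone methides available through the ortho-OH and the para-OH are attacked at the same exocyclic carbon, so both converge on one product. On the nucleophile, C5 of the pyranone is blocked by methyl so C3 is the only nucleophilic carbon, and O-alkylation at O4 is reversible under the conditions whereas C-alkylation is made irreversible by rearomatisation. Excess pyranone and removal of Me2NH in the nitrogen stream should suppress amine re-addition and hetero-Diels–Alder capture of 12 by the prenyl olefin.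

**Compound list**
1 | methyl 3-oxopentanoate | CCC(=O)CC(=O)OC | starting material
2 | N-methoxy-N-methylpropanamide | CCC(=O)N(C)OC | starting material
3 | methyl 4-methyl-3,5-dioxoheptanoate (racemic at C4, largely enolised) | CCC(=O)C(C)C(=O)CC(=O)OC | intermediate
4 | 6-ethyl-4-hydroxy-5-methyl-2H-pyran-2-one | CCc1oc(=O)cc(O)c1C | intermediate
5 | (2R)-2-methylbutanoic acid | CC[C@@H](C)C(O)=O | starting material
6 | phloroglucinol (benzene-1,3,5-triol) | Oc1cc(O)cc(O)c1 | starting material
7 | (2R)-2-methylbutanoyl chloride (not isolated) | CC[C@@H](C)C(Cl)=O | intermediate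
8 | (2R)-2-methyl-1-(2,4,6-trihydroxyphenyl)butan-1-one | CC[C@@H](C)C(=O)c1c(O)cc(O)cc1O | intermediate
9 | (2R)-2-methyl-1-[2,4,6-trihydroxy-3-(3-methylbut-2-en-1-yl)phenyl]butan-1-one | CC[C@@H](C)C(=O)c1c(O)cc(O)c(CC=C(C)C)c1O | intermediate
10 | (2R)-1-[2,6-dihydroxy-4-methoxy-3-(3-methylbut-2-en-1-yl)phenyl]-2-methylbutan-1-one | CC[C@@H](C)C(=O)c1c(O)cc(OC)c(CC=C(C)C)c1O | intermediate
11 | (2R)-1-{3-[(dimethylamino)methyl]-2,6-dihydroxy-4-methoxy-5-(3-methylbut-2-en-1-yl)phenyl}-2-methylbutan-1-one | CC[C@@H](C)C(=O)c1c(O)c(CN(C)C)c(OC)c(CC=C(C)C)c1O | intermediate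
12 | 3-hydroxy-5-methoxy-6-methylidene-2-[(2R)-2-methylbutanoyl]-4-(3-methylbut-2-en-1-yl)cyclohexa-2,4-dien-1-one (ortho-quinone methide, not isolated) | C=C1C(=O)C(C(=O)[C@H](C)CC)=C(O)C(CC=C(C)C)=C1OC | intermediate
13 | 6-ethyl-4-hydroxy-5-methyl-3-{[2,4-dihydroxy-6-methoxy-3-((2R)-2-methylbutanoyl)-5-(3-methylbut-2-en-1-yl)phenyl]methyl}-2H-pyran-2-one | CCc1oc(=O)c(Cc2c(O)c(C(=O)[C@H](C)CC)c(O)c(CC=C(C)C)c2OC)c(O)c1C | target

**Total step count:** 7
**Longest linear sequence:** 5 steps (steps 3 to 7, from 5 and 6 to 13)

**Steps most likely to fail**

1. Step 7 (key coupling). The quinone methide may be consumed by self-condensation, by hetero-Diels–Alder reaction with the prenyl olefin of a second molecule, or by re-addition of dimethylamine faster than it is captured at C3 of the pyranone. The fallback sets out from 10 and comes back to the route at 13; it makes the same bond by carbonyl condensation and transfer hydrogenation instead of quinone-methide alkylation. Vilsmeier–Haack formylation of 10 (POCl3, DMF, EtOAc, 0 °C to rt; aq. NaOAc) at the only free ring carbon should give 2,4-dihydroxy-6-methoxy-3-[(2R)-2-methylbutanoyl]-5-(3-methylbut-2-en-1-yl)benzaldehyde F1. Proline-catalysed three-component reductive alkylation of 4 with this aldehyde and Hantzsch ester (EtOH, rt to 50 °C) should then pass through the Knoevenagel adduct 3-(arylmethylidene)-6-ethyl-5-methyl-2H-pyran-2,4(3H)-dione F2 (not isolated), whose exocyclic double bond is reduced in situ by hydride transfer to give 13.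

2. Step 4 (C-prenylation). Mono-C-selectivity may be lost through O-prenylation, a second prenylation at the remaining ring carbon and geminal, dearomatising prenylation of the phenoxide. The fallback sets out from 8 and comes back at 9; it replaces phenoxide alkylation by acid-mediated Friedel–Crafts prenylation of the neutral phenol with 2-methylbut-3-en-2-ol and BF3·OEt2 in dioxane at rt, where O-alkylation and geminal dialkylation of an anion cannot occur. It makes no new compound (F0).

3. Step 5 (selective O-methylation). Site selectivity may be lost, with methylation at a chelated ortho-OH or twofold methylation, because the neighbouring prenyl group shields the 4-OH. The fallback sets out from 8 and comes back at 10; it reverses the order of events. Methylation of 8 (Me2SO4, K2CO3, acetone), where the 4-OH is unhindered, should give (2R)-1-(2,6-dihydroxy-4-methoxyphenyl)-2-methylbutan-1-one F3. C-prenylation of this symmetric ketone (prenyl bromide, DBU, THF, 0 °C to rt; the two free ring carbons are equivalent) should then give 10.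

**Further compounds**
F1 | step 7 | 2,4-dihydroxy-6-methoxy-3-[(2R)-2-methylbutanoyl]-5-(3-methylbut-2-en-1-yl)benzaldehyde | CC[C@@H](C)C(=O)c1c(O)c(C=O)c(OC)c(CC=C(C)C)c1O
F2 | step 7 | 3-(arylmethylidene)-6-ethyl-5-methyl-2H-pyran-2,4(3H)-dione (Knoevenagel adduct of F1 and 4, not isolated) | CCC1=C(C)C(=O)C(=Cc2c(O)c(C(=O)[C@H](C)CC)c(O)c(CC=C(C)C)c2OC)C(=O)O1
F0 | step 4 | none | none
F3 | step 5 | (2R)-1-(2,6-dihydroxy-4-methoxyphenyl)-2-methylbutan-1-one | CC[C@@H](C)C(=O)c1c(O)cc(OC)cc1O
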